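**Retrosynthetic overview**

1. Target 24 ⇐ MOM removal ⇐ C7–H borylation/oxidation of the 7-deoxy flavan-3-ol 5-gallate 21; the 7-OH arrives after the ester, so only O5 is ever acylated.
2. Chroman ring of 21 ⇐ ring expansion of trans-2-aryl-3-(hydroxymethyl)-2,3-dihydrobenzofuran 19 by a 1,2-shift of the A ring (phenonium ion) with water entering at C3 (key step, sets C3).
3. 19 ⇐ 5-exo aryl-radical cyclisation/oxygenation of the o-iodoaryl 1-arylallyl ether 17 (furan ring, C3 trans to C2).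
4. 17 ⇐ esterification of phenol 10 with acid 16; 10 ⇐ Ir-catalysed asymmetric allylic etherification of 2-iodoresorcinol 2 with cinnamyl carbonate 9 (sets C2).
5. 9 and 16 ⇐ catechol bis-MOM ether 4 (bromination/Heck with methyl acrylate; ortho-lithiation/oxidation, C–H borylation, CO2). Ring order: arenes from resorcinol and catechol → dihydrofuran ring → pyran ring by expansion.

Assumption: single-atom and C1 donors (I2, MOMCl, ClCO2Me, CO2, O2, H2O, Oxone, B2pin2) are treated as reagents, and the phosphoramidite antipode in step 7 is the one that delivers the (S)-ether (both antipodes are available).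

**Route**

Step 1
Reactants: 1 resorcinol
Product: 2 2-iodobenzene-1,3-diol
Conditions: I2, NaHCO3, H2O, 0 °C → rt
Reagents that add atoms: iodine, II
Why: Electrophilic aromatic iodination of the resorcinol phenoxide in water goes to C2 between the two hydroxyls (a known preparation); no stereocentre.

Step 2
Reactants: 3 catechol
Product: 4 1,2-bis(methoxymethoxy)benzene
Conditions: NaH, MOMCl, DMF, 0 °C → rt
Reagents that add atoms: chloromethyl methyl ether, COCCl
Why: Williamson O-alkylation (MOM protection) of both phenoxides gives acetal ethers that direct the later lithiation and survive the basic, Pd, Ir and radical steps.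

Step 3
Reactants: 4 1,2-bis(methoxymethoxy)benzene
Product: 5 4-bromo-1,2-bis(methoxymethoxy)benzene
Conditions: NBS, MeCN, 0 °C → rt
Reagents that add atoms: N-bromosuccinimide, O=C1CCC(=O)N1Br
Why: Electrophilic aromatic bromination of the 1,2-dialkoxyarene occurs para to one oxygen (C4) under neutral conditions that spare the MOM acetals.

Step 4
Reactants: 5 4-bromo-1,2-bis(methoxymethoxy)benzene; 6 methyl acrylate
Product: 7 methyl (2E)-3-[3,4-bis(methoxymethoxy)phenyl]prop-2-enoate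
Conditions: Pd(OAc)2 (2 mol %), P(o-tol)3 (4 mol %), Et3N, DMF, 100 °C
Reagents that add atoms: none
Why: Mizoroki–Heck coupling of the aryl bromide with the acrylate gives the (E)-cinnamate and installs the three carbons that become C2, C3 and C4.

Step 5
Reactants: 7 methyl (2E)-3-[3,4-bis(methoxymethoxy)phenyl]prop-2-enoate
Product: 8 (2E)-3-[3,4-bis(methoxymethoxy)phenyl]prop-2-en-1-ol
Conditions: DIBAL-H (2.2 equiv), CH2Cl2, −78 °C; Rochelle salt work-up
Reagents that add atoms: none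
Why: DIBAL-H 1,2-reduction of the enoate gives the (E)-allylic alcohol without touching the alkene or the acetals.

Step 6
Reactants: 8 (2E)-3-[3,4-bis(methoxymethoxy)phenyl]prop-2-en-1-ol
Product: 9 (2E)-3-[3,4-bis(methoxymethoxy)phenyl]prop-2-en-1-yl methyl carbonate
Conditions: ClCO2Me, pyridine, CH2Cl2, 0 °C
Reagents that add atoms: methyl chloroformate, COC(=O)Cl
Why: O-acylation gives the linear allylic carbonate, the standard electrophile for iridium-catalysed allylic substitution.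

Step 7
Reactants: 9 (2E)-3-[3,4-bis(methoxymethoxy)phenyl]prop-2-en-1-yl methyl carbonate; 2 2-iodobenzene-1,3-diol
Product: 10 3-({(1S)-1-[3,4-bis(methoxymethoxy)phenyl]prop-2-en-1-yl}oxy)-2-iodophenol
Conditions: 2 (2.5 equiv), [Ir(cod)Cl]2 (2 mol %), (Sa,S,S)-phosphoramidite L (Feringa type, 4 mol %), K3PO4, THF, 35 °C
Reagents that add atoms: none
Why: Ir-catalysed asymmetric allylic etherification: the phenoxide attacks the substituted terminus of the (π-allyl)Ir–phosphoramidite complex to give the branched ether, setting the benzylic C–O centre (future C2) as S under catalyst control (≥90% ee expected), with excess symmetric diol 2 suppressing bis-allylation.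

Step 8
Reactants: 4 1,2-bis(methoxymethoxy)benzene
Product: 13 2,3-bis(methoxymethoxy)phenol, via aryllithium 11 (not isolated), via dimethyl arylboronate 12 (not isolated)
Conditions: n-BuLi, THF, 0 °C; B(OMe)3, −78 °C → rt; then AcOH, 30% H2O2, 0 °C → rt
Reagents that add atoms: n-butyllithium, [Li]CCCC (lithium of 11); trimethyl borate, COB(OC)OC (boron of 12); hydrogen peroxide, OO (oxygen of 13)
Why: MOM-directed ortho-metalation at C3, borylation and oxidative C–B to C–O conversion give the 1,2,3-trioxygenated ring of the galloyl unit.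

Step 9
Reactants: 13 2,3-bis(methoxymethoxy)phenol
Product: 14 1,2,3-tris(methoxymethoxy)benzene
Conditions: NaH, MOMCl, DMF, 0 °C → rt
Reagents that add atoms: chloromethyl methyl ether, COCCl
Why: Williamson O-alkylation (MOM protection) of the new phenol gives a uniformly protected pyrogallol ether.

Step 10
Reactants: 14 1,2,3-tris(methoxymethoxy)benzene
Product: 15 4,4,5,5-tetramethyl-2-[3,4,5-tris(methoxymethoxy)phenyl]-1,3,2-dioxaborolane
Conditions: [Ir(OMe)(cod)]2 (1.5 mol %), dtbpy (3 mol %), B2pin2, THF, 80 °C; volatiles removed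
Reagents that add atoms: bis(pinacolato)diboron, CC1(C)OB(OC1(C)C)B1OC(C)(C)C(C)(C)O1
Why: Sterically controlled Ir-catalysed arene C–H borylation goes to C5, the only C–H without an ortho substituent in a 1,2,3-trisubstituted benzene.

Step 11
Reactants: 15 4,4,5,5-tetramethyl-2-[3,4,5-tris(methoxymethoxy)phenyl]-1,3,2-dioxaborolane
Product: 16 3,4,5-tris(methoxymethoxy)benzoic acid
Conditions: CO2 (1 atm), (IPr)CuCl (3 mol %), KOt-Bu (1.1 equiv), THF, 70 °C; then aq. KHSO4 to pH 4, 0 °C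
Reagents that add atoms: carbon dioxide, O=C=O
Why: Copper(I)–NHC-catalysed carboxylation of the arylboronate (transmetalation to aryl–Cu, CO2 insertion) gives the protected gallic acid.

Step 12
Reactants: 10 3-({(1S)-1-[3,4-bis(methoxymethoxy)phenyl]prop-2-en-1-yl}oxy)-2-iodophenol; 16 3,4,5-tris(methoxymethoxy)benzoic acid
Product: 17 3-({(1S)-1-[3,4-bis(methoxymethoxy)phenyl]prop-2-en-1-yl}oxy)-2-iodophenyl 3,4,5-tris(methoxymethoxy)benzoate
Conditions: EDC·HCl, DMAP (0.2 equiv), CH2Cl2, 0 °C → rt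
Reagents that add atoms: none
Why: Steglich (carbodiimide/DMAP) esterification of the only free hydroxyl, the o-iodophenol that becomes O5, so no phenol/alcohol selectivity arises and the C2 centre is untouched.

Step 13
Reactants: 17 3-({(1S)-1-[3,4-bis(methoxymethoxy)phenyl]prop-2-en-1-yl}oxy)-2-iodophenyl 3,4,5-tris(methoxymethoxy)benzoate
Product: 19 (2S,3R)-2-[3,4-bis(methoxymethoxy)phenyl]-3-(hydroxymethyl)-2,3-dihydro-1-benzofuran-4-yl 3,4,5-tris(methoxymethoxy)benzoate, via hydroperoxide 18 (not isolated)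
Conditions: Bu3SnH (2.5 equiv, slow addition), dry air (bubbling), toluene, rt
Reagents that add atoms: dioxygen, O=O
Why: Tin hydride/O2 oxygenative radical cyclisation: the aryl radical closes 5-exo-trig and the primary radical is trapped by O2, the C2 aryl group sitting pseudo-equatorial in the Beckwith chair-like transition state so that C3 forms trans to it (3R, about 4:1 expected, cis isomer removed by chromatography).

Step 14
Reactants: 19 (2S,3R)-2-[3,4-bis(methoxymethoxy)phenyl]-3-(hydroxymethyl)-2,3-dihydro-1-benzofuran-4-yl 3,4,5-tris(methoxymethoxy)benzoate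
Product: 21 (2R,3S)-2-[3,4-bis(methoxymethoxy)phenyl]-3-hydroxy-3,4-dihydro-2H-chromen-5-yl 3,4,5-tris(methoxymethoxy)benzoate, via mesylate 20 (not isolated)
Conditions: MsCl, Et3N, CH2Cl2, −20 °C; then HFIP/H2O (4:1), NaHCO3, 45 °C
Reagents that add atoms: methanesulfonyl chloride, CS(=O)(=O)Cl (in 20); water, O (3-OH of 21)
Why: Proposed new method: the primary mesylate ionises with anchimeric assistance from the o-alkoxy A ring (Ar1-3 participation) to a strained phenonium ion, which water opens at the ring-fusion carbon C3 anti to the departing aryl bond, so the aryl group shifts 1,2 to the former CH2 (new C4–C4a bond), the dihydrobenzofuran becomes the chroman and the 3-OH is installed with inversion trans to the untouched C2 aryl (3S); the closest known reaction type is the neophyl/phenonium solvolytic rearrangement of β-arylalkyl sulfonates (and the related ring expansions of 1-indanylmethyl sulfonates and prolinol-derived aziridinium ions), not yet shown on 2-aryl-3-(sulfonyloxymethyl)-2,3-dihydrobenzofurans as a flavan-3-ol synthesis.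

Step 15
Reactants: 21 (2R,3S)-2-[3,4-bis(methoxymethoxy)phenyl]-3-hydroxy-3,4-dihydro-2H-chromen-5-yl 3,4,5-tris(methoxymethoxy)benzoate
Product: 23 (2R,3S)-2-[3,4-bis(methoxymethoxy)phenyl]-3,7-dihydroxy-3,4-dihydro-2H-chromen-5-yl 3,4,5-tris(methoxymethoxy)benzoate, via 7-boronate 22 (not isolated)
Conditions: [Ir(OMe)(cod)]2 (3 mol %), dtbpy (6 mol %), B2pin2 (1.5 equiv), THF, 70 °C; volatiles removed; then Oxone, acetone/H2O, 0 °C
Reagents that add atoms: bis(pinacolato)diboron, CC1(C)OB(OC1(C)C)B1OC(C)(C)C(C)(C)O1 (boron of 22); potassium peroxymonosulfate, [K+].[O-]S(=O)(=O)OO (7-oxygen of 23)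
Why: Sterically controlled Ir-catalysed arene C–H borylation then ipso-oxidation: C7–H is the only aromatic C–H in 21 with no ortho substituent (every B-ring and galloyl C–H has one), and acidic Oxone converts C–B to C–OH without cleaving the aryl ester or the transient 3-O-boryl group irreversibly.

Step 16
Reactants: 23 (2R,3S)-2-[3,4-bis(methoxymethoxy)phenyl]-3,7-dihydroxy-3,4-dihydro-2H-chromen-5-yl 3,4,5-tris(methoxymethoxy)benzoate
Product: 24 catechin 5-O-gallate [(2R,3S)-2-(3,4-dihydroxyphenyl)-3,7-dihydroxy-3,4-dihydro-2H-chromen-5-yl 3,4,5-trihydroxybenzoate]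
Conditions: ZnBr2 (5 equiv), n-PrSH (10 equiv), CH2Cl2, 0 °C → rt
Reagents that add atoms: none
Why: Lewis acid/thiol cleavage of the five MOM acetals (transfer of CH2OMe to the thiol) is non-basic and non-alcoholytic, so the phenolic gallate ester and both stereocentres survive.

**Compound list**

1 | resorcinol (benzene-1,3-diol) | Oc1cccc(O)c1 | starting material
2 | 2-iodobenzene-1,3-diol | Oc1cccc(O)c1I | intermediate
3 | catechol (benzene-1,2-diol) | Oc1ccccc1O | starting material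
4 | 1,2-bis(methoxymethoxy)benzene | COCOc1ccccc1OCOC | intermediate
5 | 4-bromo-1,2-bis(methoxymethoxy)benzene | COCOc1ccc(Br)cc1OCOC | intermediate
6 | methyl acrylate | C=CC(=O)OC | starting material
7 | methyl (2E)-3-[3,4-bis(methoxymethoxy)phenyl]prop-2-enoate | COC(=O)/C=C/c1ccc(OCOC)c(OCOC)c1 | intermediate
8 | (2E)-3-[3,4-bis(methoxymethoxy)phenyl]prop-2-en-1-ol | OC/C=C/c1ccc(OCOC)c(OCOC)c1 | intermediate
9 | (2E)-3-[3,4-bis(methoxymethoxy)phenyl]prop-2-en-1-yl methyl carbonate | COC(=O)OC/C=C/c1ccc(OCOC)c(OCOC)c1 | intermediate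
10 | 3-({(1S)-1-[3,4-bis(methoxymethoxy)phenyl]prop-2-en-1-yl}oxy)-2-iodophenol | C=C[C@H](Oc1cccc(O)c1I)c1ccc(OCOC)c(OCOC)c1 | intermediate
11 | [2,3-bis(methoxymethoxy)phenyl]lithium | [Li]c1cccc(OCOC)c1OCOC | intermediate
12 | dimethyl [2,3-bis(methoxymethoxy)phenyl]boronate | COB(OC)c1cccc(OCOC)c1OCOC | intermediate
13 | 2,3-bis(methoxymethoxy)phenol | Oc1cccc(OCOC)c1OCOC | intermediate
14 | 1,2,3-tris(methoxymethoxy)benzene | COCOc1cccc(OCOC)c1OCOC | intermediate
15 | 4,4,5,5-tetramethyl-2-[3,4,5-tris(methoxymethoxy)phenyl]-1,3,2-dioxaborolane | COCOc1cc(B2OC(C)(C)C(C)(C)O2)cc(OCOC)c1OCOC | intermediate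
16 | 3,4,5-tris(methoxymethoxy)benzoic acid | COCOc1cc(C(=O)O)cc(OCOC)c1OCOC | intermediate
17 | 3-({(1S)-1-[3,4-bis(methoxymethoxy)phenyl]prop-2-en-1-yl}oxy)-2-iodophenyl 3,4,5-tris(methoxymethoxy)benzoate | C=C[C@H](Oc1cccc(OC(=O)c2cc(OCOC)c(OCOC)c(OCOC)c2)c1I)c1ccc(OCOC)c(OCOC)c1 | intermediate
18 | (2S,3R)-2-[3,4-bis(methoxymethoxy)phenyl]-3-(hydroperoxymethyl)-2,3-dihydro-1-benzofuran-4-yl 3,4,5-tris(methoxymethoxy)benzoate (trans) | OOC[C@@H]1[C@@H](c2ccc(OCOC)c(OCOC)c2)Oc2cccc(OC(=O)c3cc(OCOC)c(OCOC)c(OCOC)c3)c12 | intermediate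
19 | (2S,3R)-2-[3,4-bis(methoxymethoxy)phenyl]-3-(hydroxymethyl)-2,3-dihydro-1-benzofuran-4-yl 3,4,5-tris(methoxymethoxy)benzoate (trans) | OC[C@@H]1[C@@H](c2ccc(OCOC)c(OCOC)c2)Oc2cccc(OC(=O)c3cc(OCOC)c(OCOC)c(OCOC)c3)c12 | intermediate
20 | (2S,3R)-2-[3,4-bis(methoxymethoxy)phenyl]-3-[(methanesulfonyloxy)methyl]-2,3-dihydro-1-benzofuran-4-yl 3,4,5-tris(methoxymethoxy)benzoate | CS(=O)(=O)OC[C@@H]1[C@@H](c2ccc(OCOC)c(OCOC)c2)Oc2cccc(OC(=O)c3cc(OCOC)c(OCOC)c(OCOC)c3)c12 | intermediate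
21 | (2R,3S)-2-[3,4-bis(methoxymethoxy)phenyl]-3-hydroxy-3,4-dihydro-2H-chromen-5-yl 3,4,5-tris(methoxymethoxy)benzoate (2,3-trans) | O=C(Oc1cccc2c1C[C@H](O)[C@@H](c1ccc(OCOC)c(OCOC)c1)O2)c1cc(OCOC)c(OCOC)c(OCOC)c1 | intermediate
22 | (2R,3S)-2-[3,4-bis(methoxymethoxy)phenyl]-3-hydroxy-7-(4,4,5,5-tetramethyl-1,3,2-dioxaborolan-2-yl)-3,4-dihydro-2H-chromen-5-yl 3,4,5-tris(methoxymethoxy)benzoate | O=C(Oc1cc(B3OC(C)(C)C(C)(C)O3)cc2c1C[C@H](O)[C@@H](c1ccc(OCOC)c(OCOC)c1)O2)c1cc(OCOC)c(OCOC)c(OCOC)c1 | intermediate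
23 | (2R,3S)-2-[3,4-bis(methoxymethoxy)phenyl]-3,7-dihydroxy-3,4-dihydro-2H-chromen-5-yl 3,4,5-tris(methoxymethoxy)benzoate | O=C(Oc1cc(O)cc2c1C[C@H](O)[C@@H](c1ccc(OCOC)c(OCOC)c1)O2)c1cc(OCOC)c(OCOC)c(OCOC)c1 | intermediate
24 | catechin 5-O-gallate, (2R,3S) | O=C(Oc1cc(O)cc2c1C[C@H](O)[C@@H](c1ccc(O)c(O)c1)O2)c1cc(O)c(O)c(O)c1 | target

**Step count and risk**

Total step count: 16. Longest linear sequence: 11 steps (3 → 4 → 5 → 7 → 8 → 9 → 10 → 17 → 19 → 21 → 23 → 24, i.e. steps 2, 3, 4, 5, 6, 7, 12, 13, 14, 15, 16).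

Three steps most likely to fail:

(a) Step 14, the proposed new ring expansion. Water may open the phenonium ion at the CH2 carbon and return 19, or proton loss may give a flavene. The fallback uses known chemistry only, sets out from iodide 17 and comes back to the route at 21, replacing steps 13 and 14. Stille coupling of 17 with tributyl(vinyl)tin (Pd2(dba)3, AsPh3, CuI, DMF, 45 °C) gives the o-vinylaryl allyl ether F1. Ring-closing metathesis (Grubbs II, CH2Cl2, 40 °C) closes the pyran ring directly to the (S)-flav-3-ene F2. Hydroboration with BH3·SMe2 (THF, 0 °C) places boron at C3 on the face opposite the C2 aryl group to give the borane F3 (not isolated), and oxidation with NaBO3·4H2O gives the 2,3-trans alcohol 21.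

(b) Step 7, the Ir-catalysed etherification. The o-iodophenoxide may react sluggishly, the diol may be bis-allylated, or branched-to-linear isomerisation may lower the ee. The fallback sets out from allylic alcohol 8 and comes back at ether 10. Sharpless asymmetric epoxidation (Ti(OiPr)4, L-(+)-diethyl tartrate, t-BuOOH, 4 Å MS, CH2Cl2, −20 °C) gives the (2S,3S)-epoxy alcohol F4. The sodium salt of 2 (3 equiv, aq. NaOH/dioxane, 60 °C) opens it at the benzylic carbon with inversion to give the aryloxy diol F5. Garegg–Samuelsson deoxygenation of the 1,2-diol (PPh3, I2, imidazole, toluene, 80 °C) gives the terminal alkene 10 with the ether stereocentre intact.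

(c) Step 15, the late C7–H borylation/oxidation. Conversion or site selectivity may be poor on the densely functionalised 21. The fallback sets out from 2 and comes back at boronate 22: the boron is installed first on the simple arene and carried as a masked hydroxyl. Compound 2 is O-borylated in situ with HBpin (2.2 equiv) and C–H borylated at C5 ([Ir(OMe)(cod)]2, dtbpy, B2pin2, THF, 80 °C) to the tris-borylated arene F6 (not isolated); methanol work-up cleaves the two B–O bonds to give the diol boronate F7. The conditions of steps 7, 12, 13 and 14 are then applied in turn. Etherification with 9 gives the allyl ether F8 and esterification with 16 gives the ester F9. Radical cyclisation/oxygenation gives, through the hydroperoxide F10 (not isolated), the alcohol F11. Mesylation gives the mesylate F12 (not isolated), whose solvolytic ring expansion gives 22; 22 is oxidised to 23 with Oxone as in step 15.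

**Further compounds**

F1 | step 14 | 3-({(1S)-1-[3,4-bis(methoxymethoxy)phenyl]prop-2-en-1-yl}oxy)-2-ethenylphenyl 3,4,5-tris(methoxymethoxy)benzoate | C=C[C@H](Oc1cccc(OC(=O)c2cc(OCOC)c(OCOC)c(OCOC)c2)c1C=C)c1ccc(OCOC)c(OCOC)c1
F2 | step 14 | (2S)-2-[3,4-bis(methoxymethoxy)phenyl]-2H-chromen-5-yl 3,4,5-tris(methoxymethoxy)benzoate | O=C(Oc1cccc2c1C=C[C@@H](c1ccc(OCOC)c(OCOC)c1)O2)c1cc(OCOC)c(OCOC)c(OCOC)c1
F3 | step 14 | (2S,3S)-3-boranyl-2-[3,4-bis(methoxymethoxy)phenyl]-3,4-dihydro-2H-chromen-5-yl 3,4,5-tris(methoxymethoxy)benzoate | O=C(Oc1cccc2c1C[C@H](B)[C@@H](c1ccc(OCOC)c(OCOC)c1)O2)c1cc(OCOC)c(OCOC)c(OCOC)c1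
F4 | step 7 | [(2S,3S)-3-[3,4-bis(methoxymethoxy)phenyl]oxiran-2-yl]methanol | OC[C@@H]1O[C@H]1c1ccc(OCOC)c(OCOC)c1
F5 | step 7 | (2S,3R)-3-[3,4-bis(methoxymethoxy)phenyl]-3-(3-hydroxy-2-iodophenoxy)propane-1,2-diol | OC[C@H](O)[C@H](Oc1cccc(O)c1I)c1ccc(OCOC)c(OCOC)c1
F6 | step 15 | 2-iodo-1,3-bis[(4,4,5,5-tetramethyl-1,3,2-dioxaborolan-2-yl)oxy]-5-(4,4,5,5-tetramethyl-1,3,2-dioxaborolan-2-yl)benzene | Ic1c(OB2OC(C)(C)C(C)(C)O2)cc(B2OC(C)(C)C(C)(C)O2)cc1OB1OC(C)(C)C(C)(C)O1
F7 | step 15 | 2-iodo-5-(4,4,5,5-tetramethyl-1,3,2-dioxaborolan-2-yl)benzene-1,3-diol | Oc1cc(B2OC(C)(C)C(C)(C)O2)cc(O)c1I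
F8 | step 15 | 3-({(1S)-1-[3,4-bis(methoxymethoxy)phenyl]prop-2-en-1-yl}oxy)-2-iodo-5-(4,4,5,5-tetramethyl-1,3,2-dioxaborolan-2-yl)phenol | C=C[C@H](Oc1cc(B2OC(C)(C)C(C)(C)O2)cc(O)c1I)c1ccc(OCOC)c(OCOC)c1
F9 | step 15 | 3-({(1S)-1-[3,4-bis(methoxymethoxy)phenyl]prop-2-en-1-yl}oxy)-2-iodo-5-(4,4,5,5-tetramethyl-1,3,2-dioxaborolan-2-yl)phenyl 3,4,5-tris(methoxymethoxy)benzoate | C=C[C@H](Oc1cc(B2OC(C)(C)C(C)(C)O2)cc(OC(=O)c2cc(OCOC)c(OCOC)c(OCOC)c2)c1I)c1ccc(OCOC)c(OCOC)c1
F10 | step 15 | (2S,3R)-2-[3,4-bis(methoxymethoxy)phenyl]-3-(hydroperoxymethyl)-6-(4,4,5,5-tetramethyl-1,3,2-dioxaborolan-2-yl)-2,3-dihydro-1-benzofuran-4-yl 3,4,5-tris(methoxymethoxy)benzoate | OOC[C@@H]1[C@@H](c2ccc(OCOC)c(OCOC)c2)Oc2cc(B3OC(C)(C)C(C)(C)O3)cc(OC(=O)c3cc(OCOC)c(OCOC)c(OCOC)c3)c12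
F11 | step 15 | (2S,3R)-2-[3,4-bis(methoxymethoxy)phenyl]-3-(hydroxymethyl)-6-(4,4,5,5-tetramethyl-1,3,2-dioxaborolan-2-yl)-2,3-dihydro-1-benzofuran-4-yl 3,4,5-tris(methoxymethoxy)benzoate | OC[C@@H]1[C@@H](c2ccc(OCOC)c(OCOC)c2)Oc2cc(B3OC(C)(C)C(C)(C)O3)cc(OC(=O)c3cc(OCOC)c(OCOC)c(OCOC)c3)c12
F12 | step 15 | (2S,3R)-2-[3,4-bis(methoxymethoxy)phenyl]-3-[(methanesulfonyloxy)methyl]-6-(4,4,5,5-tetramethyl-1,3,2-dioxaborolan-2-yl)-2,3-dihydro-1-benzofuran-4-yl 3,4,5-tris(methoxymethoxy)benzoate | CS(=O)(=O)OC[C@@H]1[C@@H](c2ccc(OCOC)c(OCOC)c2)Oc2cc(B3OC(C)(C)C(C)(C)O3)cc(OC(=O)c3cc(OCOC)c(OCOC)c(OCOC)c3)c12
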